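**Plan**

1. Cuts: first the depside C–O bond between the ring A carbonyl carbon and O-4 of ring B; then ring A at C1–C2, C2–C3, C4–C5 and C5–C6, leaving a benzyl (E)-3-(diazoacetyl)hex-2-enoate and methoxyethyne; the enone behind the diazoketone is cut at its C=C bond into hexan-2-one and glyoxylic acid.
2. Enabling feature: in ring A the C2 phenol and the C4 methoxy group are meta to each other across an unsubstituted C3, and the carboxyl carbon sits on C1 next to the phenol. A ketene carbon (C2), the two carbons of an alkoxyethyne (C3, C4) and an acrylate terminus (C1) deliver exactly this pattern.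
3. Forward: the chain is assembled by aldol condensation, esterified and turned into the diazoketone; ring A, the only ring formed, arises in the photochemical benzannulation. Ring B is bought as olivetolic acid and adjusted (benzyl ester, 2-O-methyl, free 4-OH); the halves are joined by esterification and the last benzyl group is removed.
4. Stereochemistry: the target has no stereocentre. The one geometric element that matters, the E double bond of the enoate, is set under thermodynamic control in the aldol condensation and disappears into ring A.
5. Choices: a benzyl ester at the vinyl terminus lets hydrogenolysis free the hindered ring A acid, and the diazo group is installed by deacylative diazo transfer so that no diazoalkane meets the electron-poor double bond.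

Key step: step 5

Remark: hexan-2-one, glyoxylic acid monohydrate, chloroacetaldehyde dimethyl acetal and olivetolic acid are taken as purchased; methoxyethyne is too volatile and labile to buy and is made fresh.

**Route**

Step 1
Reactants: 1 hexan-2-one; 2 glyoxylic acid (commercial monohydrate)
Product: 3 (E)-3-acetylhex-2-enoic acid
Conditions: 85% H3PO4, excess 1, 80 °C
Reagents that add atoms: none
Why: Acid-catalysed aldol condensation of a methyl alkyl ketone with glyoxylic acid: the more substituted enol reacts at C3 of 1, and the E acid (acetyl trans to carboxyl) is the stable open-chain product because the Z isomer can persist only as its lactol.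

Step 2
Reactants: 3 (E)-3-acetylhex-2-enoic acid
Product: 4 benzyl (E)-3-acetylhex-2-enoate
Conditions: BnBr, KHCO3, DMF, 20 °C
Reagents that add atoms: benzyl bromide, BrCc1ccccc1
Why: Carboxylate O-alkylation (SN2) under bicarbonate is mild enough to leave the enone geometry and the acidic γ-hydrogens untouched.

Step 3
Reactants: 4 benzyl (E)-3-acetylhex-2-enoate
Product: 6 benzyl (E)-3-(2-diazoacetyl)hex-2-enoate, via trifluoroacetyl diketone 5 (not isolated)
Conditions: LiN(SiMe3)2, THF, −78 °C; CF3CO2CH2CF3, −78 °C; aqueous HCl work-up, crude 5 taken on; then 4-acetamidobenzenesulfonyl azide, Et3N, H2O, MeCN, 20 °C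
Reagents that add atoms: 4-acetamidobenzenesulfonyl azide, CC(=O)Nc1ccc(cc1)S(=O)(=O)N=[N+]=[N-]; 2,2,2-trifluoroethyl trifluoroacetate, O=C(OCC(F)(F)F)C(F)(F)F (its trifluoroacetyl group stays in 5 only)
Why: Detrifluoroacetylative diazo transfer: kinetic deprotonation of the methyl ketone, Claisen trifluoroacetylation to 5 and Regitz-type diazo transfer with loss of the trifluoroacetyl group give the α′-diazo enone without exposing the electron-poor double bond to a diazoalkane, which would add to it as a 1,3-dipole.

Step 4
Reactants: 7 chloroacetaldehyde dimethyl acetal (2-chloro-1,1-dimethoxyethane)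
Product: 9 methoxyethyne, via sodium methoxyethynide 8 (not isolated)
Conditions: NaNH2 (3 equiv), liquid NH3, −33 °C; then satd aq NH4Cl, −70 °C; distilled into cold CH2Cl2
Reagents that add atoms: sodium amide, [Na+].[NH2-] (its sodium stays in 8 only)
Why: Base-induced double β-elimination (loss of methanol, then of HCl) is the standard preparation of alkoxyethynes from chloroacetaldehyde acetals, the third equivalent of base holding the product as acetylide 8 until the quench.

Step 5
Reactants: 6 benzyl (E)-3-(2-diazoacetyl)hex-2-enoate; 9 methoxyethyne
Product: 14 benzyl 2-hydroxy-4-methoxy-6-propylbenzoate, via vinylketene 10 (not isolated), via 4-alkenylcyclobutenone 11 (not isolated), via dienylketene 12 (not isolated), via cyclohexadienone 13 (not isolated)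
Conditions: 9 (4 equiv), degassed CH2Cl2, hν (254 nm, low-pressure mercury lamp, quartz), 20 °C; then toluene, 80 °C
Reagents that add atoms: none
Why: Light expels N2 from 6 and the alkenyl group migrates to the former diazo carbon (photochemical Wolff rearrangement) to give vinylketene 10; the nucleophilic CH carbon of 9 then bonds to the ketene carbonyl carbon in a [2+2] cycloaddition to 11, which opens by 4π electrocyclic reaction to dienylketene 12. Ring A closes by 6π electrocyclisation of 12 between the ketene carbon and the ester-bearing terminus, and cyclohexadienone 13 tautomerises to the phenol; the warm-up completes the two electrocyclic steps. The closest known reaction type is the Danheiser benzannulation of α,β-unsaturated α′-diazo ketones with alkoxyalkynes. No stereocentre is created that survives, since the sp3 carbon of 13 is lost on aromatisation. The step needs the regiochemistry of the [2+2] addition, which the polarised ynol ether secures (methoxy meta to the new hydroxyl and para to the ester), and it needs the ester on the outside of the triene, which the E geometry of 6 secures and which also blocks closure of 10 through the ester oxygen to a 2-pyranone. Because the phenol of 14 is held in a hydrogen bond to its ester, acylation of the product by the ketene should stay slow.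

Step 6
Reactants: 14 benzyl 2-hydroxy-4-methoxy-6-propylbenzoate
Product: 15 2-hydroxy-4-methoxy-6-propylbenzoic acid
Conditions: H2 (1 atm), Pd/C (10 wt% palladium on carbon), EtOAc, 20 °C
Reagents that add atoms: none
Why: Hydrogenolysis of the benzyl ester frees the acid under neutral conditions at room temperature, avoiding the forcing saponification a doubly ortho-substituted salicylate would need and the decarboxylation that heat or strong acid could provoke.

Step 7
Reactants: 16 olivetolic acid (2,4-dihydroxy-6-pentylbenzoic acid)
Product: 17 benzyl 2,4-dihydroxy-6-pentylbenzoate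
Conditions: BnBr (1.0 equiv), KHCO3, DMF, 40 °C
Reagents that add atoms: benzyl bromide, BrCc1ccccc1
Why: Chemoselective carboxylate benzylation (SN2): bicarbonate deprotonates only the acid, so neither phenol is alkylated.

Step 8
Reactants: 17 benzyl 2,4-dihydroxy-6-pentylbenzoate
Product: 18 benzyl 2-hydroxy-6-pentyl-4-(prop-2-en-1-yloxy)benzoate
Conditions: allyl bromide (1.05 equiv), K2CO3, acetone, reflux
Reagents that add atoms: allyl bromide, C=CCBr
Why: Williamson etherification goes to the free 4-OH, which is more acidic and more nucleophilic than the 2-OH locked in a hydrogen bond to the ester carbonyl.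

Step 9
Reactants: 18 benzyl 2-hydroxy-6-pentyl-4-(prop-2-en-1-yloxy)benzoate
Product: 19 benzyl 2-methoxy-6-pentyl-4-(prop-2-en-1-yloxy)benzoate
Conditions: MeI (excess), K2CO3, DMF, 50 °C
Reagents that add atoms: iodomethane, CI
Why: Williamson methylation of the remaining chelated 2-OH under more forcing conditions, to which the allyl ether and the benzyl ester are inert.

Step 10
Reactants: 19 benzyl 2-methoxy-6-pentyl-4-(prop-2-en-1-yloxy)benzoate
Product: 20 benzyl 4-hydroxy-2-methoxy-6-pentylbenzoate
Conditions: Pd(PPh3)4 (2 mol%), morpholine, THF, 20 °C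
Reagents that add atoms: none
Why: Tsuji–Trost deallylation: zerovalent palladium ionises the allyl aryl ether to a π-allyl complex that morpholine captures, leaving the benzyl ester and the methyl ether untouched.

Step 11
Reactants: 15 2-hydroxy-4-methoxy-6-propylbenzoic acid; 20 benzyl 4-hydroxy-2-methoxy-6-pentylbenzoate
Product: 22 benzyl 4-[(2-hydroxy-4-methoxy-6-propylbenzoyl)oxy]-2-methoxy-6-pentylbenzoate, via mixed trifluoroacetic anhydride 21 (not isolated)
Conditions: (CF3CO)2O, toluene, 20 °C
Reagents that add atoms: trifluoroacetic anhydride, O=C(OC(=O)C(F)(F)F)C(F)(F)F (its trifluoroacetyl group stays in 21 only)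
Why: Depside esterification through the mixed trifluoroacetic anhydride is the established way to join 2-hydroxy-4-alkoxy-6-alkylbenzoic acids to benzyl hydroxybenzoates, the chelated and hindered 2-OH of ring A not competing with the free 4-OH of 20.

Step 12
Reactants: 22 benzyl 4-[(2-hydroxy-4-methoxy-6-propylbenzoyl)oxy]-2-methoxy-6-pentylbenzoate
Product: 23 4-[(2-hydroxy-4-methoxy-6-propylbenzoyl)oxy]-2-methoxy-6-pentylbenzoic acid
Conditions: H2 (1 atm), Pd/C (10 wt% palladium on carbon), EtOAc, 20 °C
Reagents that add atoms: none
Why: Hydrogenolysis of the benzyl ester, to which the hindered aryl ester link, the methyl ethers and the phenol are stable.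

**Compound list**

1 | hexan-2-one | CCCCC(C)=O | starting material
2 | glyoxylic acid (used as the monohydrate) | O=CC(=O)O | starting material
3 | (E)-3-acetylhex-2-enoic acid | CC(=O)/C(CCC)=C/C(=O)O | intermediate
4 | benzyl (E)-3-acetylhex-2-enoate | CC(=O)/C(CCC)=C/C(=O)OCc1ccccc1 | intermediate
5 | benzyl (E)-3-(4,4,4-trifluoro-3-oxobutanoyl)hex-2-enoate | O=C(CC(=O)C(F)(F)F)/C(CCC)=C/C(=O)OCc1ccccc1 | intermediate (not isolated)
6 | benzyl (E)-3-(2-diazoacetyl)hex-2-enoate | [N-]=[N+]=CC(=O)/C(CCC)=C/C(=O)OCc1ccccc1 | intermediate
7 | chloroacetaldehyde dimethyl acetal (2-chloro-1,1-dimethoxyethane) | COC(CCl)OC | starting material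
8 | sodium methoxyethynide | [Na+].[C-]#COC | intermediate (not isolated)
9 | methoxyethyne | C#COC | intermediate
10 | benzyl (E)-5-oxo-3-propylpenta-2,4-dienoate | O=C=C/C(CCC)=C/C(=O)OCc1ccccc1 | intermediate (not isolated)
11 | benzyl (E)-3-(2-methoxy-4-oxocyclobut-2-en-1-yl)hex-2-enoate (racemic) | COC1=CC(=O)C1/C(CCC)=C/C(=O)OCc1ccccc1 | intermediate (not isolated)
12 | benzyl (2E,4E)-5-methoxy-7-oxo-3-propylhepta-2,4,6-trienoate | O=C=C/C(OC)=C\C(CCC)=C\C(=O)OCc1ccccc1 | intermediate (not isolated)
13 | benzyl 4-methoxy-2-oxo-6-propylcyclohexa-3,5-diene-1-carboxylate (racemic) | CCCC1=CC(OC)=CC(=O)C1C(=O)OCc1ccccc1 | intermediate (not isolated)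
14 | benzyl 2-hydroxy-4-methoxy-6-propylbenzoate | CCCc1cc(OC)cc(O)c1C(=O)OCc1ccccc1 | intermediate
15 | 2-hydroxy-4-methoxy-6-propylbenzoic acid | CCCc1cc(OC)cc(O)c1C(=O)O | intermediate
16 | olivetolic acid (2,4-dihydroxy-6-pentylbenzoic acid) | CCCCCc1cc(O)cc(O)c1C(=O)O | starting material
17 | benzyl 2,4-dihydroxy-6-pentylbenzoate | CCCCCc1cc(O)cc(O)c1C(=O)OCc1ccccc1 | intermediate
18 | benzyl 2-hydroxy-6-pentyl-4-(prop-2-en-1-yloxy)benzoate | CCCCCc1cc(OCC=C)cc(O)c1C(=O)OCc1ccccc1 | intermediate
19 | benzyl 2-methoxy-6-pentyl-4-(prop-2-en-1-yloxy)benzoate | CCCCCc1cc(OCC=C)cc(OC)c1C(=O)OCc1ccccc1 | intermediate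
20 | benzyl 4-hydroxy-2-methoxy-6-pentylbenzoate | CCCCCc1cc(O)cc(OC)c1C(=O)OCc1ccccc1 | intermediate
21 | 2-hydroxy-4-methoxy-6-propylbenzoic trifluoroacetic anhydride | CCCc1cc(OC)cc(O)c1C(=O)OC(=O)C(F)(F)F | intermediate (not isolated)
22 | benzyl 4-[(2-hydroxy-4-methoxy-6-propylbenzoyl)oxy]-2-methoxy-6-pentylbenzoate | CCCCCc1cc(OC(=O)c2c(O)cc(OC)cc2CCC)cc(OC)c1C(=O)OCc1ccccc1 | intermediate
23 | 4-[(2-hydroxy-4-methoxy-6-propylbenzoyl)oxy]-2-methoxy-6-pentylbenzoic acid | CCCCCc1cc(OC(=O)c2c(O)cc(OC)cc2CCC)cc(OC)c1C(=O)O | target

**Step count and risks**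

Total steps: 12. Longest linear sequence: 7 steps (1, 2, 3, 5, 6, 11, 12).

Steps most likely to fail:

1. Step 5 (benzannulation). Under 254 nm light the enoate double bond may isomerise before or after loss of nitrogen, turning the ester inward so that the vinylketene closes through the ester oxygen instead of adding the alkyne. The volatile ynol ether may also evaporate or polymerise, and the product phenol may be photolysed further. The fallback generates the same ketene in the dark and sets out from 6. Silver-catalysed Wolff rearrangement (PhCO2Ag, Et3N, THF–H2O, 20 °C) with capture of the ketene by water should give (E)-5-(benzyloxy)-5-oxo-3-propylpent-3-enoic acid F1. Oxalyl chloride with catalytic DMF in CH2Cl2 converts it to benzyl (E)-5-chloro-5-oxo-3-propylpent-2-enoate F2. Slow addition of Et3N to F2 and 9 in toluene at 0 °C, then warming to 80 °C, dehydrochlorinates F2 to vinylketene 10, which follows the thermal sequence through 11, 12 and 13 and comes back to the route at 14.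

2. Step 3 (diazo transfer). The amide base or the lithium enolate may add in conjugate fashion to the doubly activated double bond, or deprotonation may occur at the γ-CH2 of the propyl chain and deconjugate the enoate, so that trifluoroacetylation at the methyl group stays incomplete. The fallback avoids an enolate and sets out from 4. Soft enolisation (Me3SiOTf, Et3N, CH2Cl2, 0 °C) should give benzyl (E)-3-[1-(trimethylsilyloxy)ethenyl]hex-2-enoate F3. N-Bromosuccinimide in THF at −78 °C brominates it to benzyl (E)-3-(2-bromoacetyl)hex-2-enoate F4. N,N′-Ditosylhydrazine and DBU in THF at 0 °C then alkylate the hydrazine and eliminate two sulfinates, which gives the diazoketone and comes back to the route at 6.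

3. Step 1 (aldol condensation). Condensation may take place at the methyl group of the ketone instead of C3, the Z isomer may be trapped as its lactol, and the hot acid may oligomerise the product. The fallback is a directed aldol reaction and sets out from 1. Me3SiCl and Et3N in hot DMF should give mainly the more substituted silyl enol ether (Z)-trimethyl(hex-2-en-2-yloxy)silane F5. Mukaiyama aldol addition to benzyl glyoxylate (TiCl4, CH2Cl2, −78 °C) gives benzyl 3-acetyl-2-hydroxyhexanoate F6. MsCl and Et3N form benzyl 3-acetyl-2-(methylsulfonyloxy)hexanoate F7, and DBU eliminates it by an E1cB pathway to the more stable E enone. This comes back to the route at 4 and makes step 2 unnecessary.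

**Further compounds**

F1 | step 5 | (E)-5-(benzyloxy)-5-oxo-3-propylpent-3-enoic acid | OC(=O)C/C(CCC)=C/C(=O)OCc1ccccc1
F2 | step 5 | benzyl (E)-5-chloro-5-oxo-3-propylpent-2-enoate | O=C(Cl)C/C(CCC)=C/C(=O)OCc1ccccc1
F3 | step 3 | benzyl (E)-3-[1-(trimethylsilyloxy)ethenyl]hex-2-enoate | C=C(O[Si](C)(C)C)/C(CCC)=C/C(=O)OCc1ccccc1
F4 | step 3 | benzyl (E)-3-(2-bromoacetyl)hex-2-enoate | BrCC(=O)/C(CCC)=C/C(=O)OCc1ccccc1
F5 | step 1 | (Z)-trimethyl(hex-2-en-2-yloxy)silane | CCC/C=C(/C)O[Si](C)(C)C
F6 | step 1 | benzyl 3-acetyl-2-hydroxyhexanoate (mixture of diastereomers) | CCCC(C(C)=O)C(O)C(=O)OCc1ccccc1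
F7 | step 1 | benzyl 3-acetyl-2-(methylsulfonyloxy)hexanoate (mixture of diastereomers) | CCCC(C(C)=O)C(OS(C)(=O)=O)C(=O)OCc1ccccc1
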